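The target joins two esculetin units through an ether from O6 of unit A to C5 of unit B. It has no stereocentre and no stereogenic double bond, so stereochemistry needs no source.
Retrosynthetic cuts, in order: the three O-methyl masks; in the pyranone of unit B, C4-H (back to C4-OH), then C3-C4 and O1-C2, which leads to a methyl salicylate; then C5-C6 and C4a-C8a of the benzene ring of unit B; last the O-C5 bond, made on a two-carbon acrylate.
Enabling feature: the benzene ring of unit B bears oxygen on C5, C6, C7 and C8a and carbon (C4) only on C4a. So C6-C7-C8-C8a is the bis-enol form of 4-methoxyacetoacetate, and C5-C4a-C4 is a propiolate whose β-carbon already holds the aryl ether oxygen.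
Forward order: both rings of unit A are bought as isoscopoletin and O6 is tied to the two-carbon unit. The benzene ring of unit B arises by cycloaddition and aromatisation, and its pyranone is closed last by an intramolecular Claisen condensation. C4 is then deoxygenated and the methyl ethers are removed.

Key step: step 5

Remark: the atoms of unit B keep their coumarin numbers (C4a, C5, C6, C7, C8, C8a) in all precursors. The mono(silyl enol ether) and the chloroacrylate are carried as E/Z mixtures because their geometry is lost in the following step. The three starting materials are taken to be purchasable.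

Step 1
Reactants: 1 methyl 4-methoxy-3-oxobutanoate (methyl 4-methoxyacetoacetate)
Product: 2 methyl 4-methoxy-3-(trimethylsilyloxy)but-2-enoate (E/Z mixture)
Conditions: Me3SiCl, Et3N, hexane, 20 °C
Reagents that add atoms: chlorotrimethylsilane, C[Si](C)(C)Cl
Why: O-silylation of the conjugated enol of a β-keto ester with a chlorosilane and a tertiary amine (silyl enol ether formation) is routine, and the geometry of the new double bond does not matter for the next step.

Step 2
Reactants: 2 methyl 4-methoxy-3-(trimethylsilyloxy)but-2-enoate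
Product: 3 (3Z)-1,4-dimethoxy-1,3-bis(trimethylsilyloxy)buta-1,3-diene (C1=C2 geometry not defined)
Conditions: LiN(i-Pr)2 (commercial solution), THF, −78 °C; Me3SiCl, −78 to 20 °C; non-aqueous work-up
Reagents that add atoms: chlorotrimethylsilane, C[Si](C)(C)Cl
Why: γ-deprotonation of the β-silyloxy enoate gives the extended dienolate, which the chlorosilane traps on the ester oxygen (the standard two-stage route from β-keto esters to 1,3-bis(silyl enol ethers)), and the methoxy group is expected to lie anti to the diene chain (3Z), although either geometry leads to the same arene later.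

Step 3
Reactants: 4 isoscopoletin (6-hydroxy-7-methoxycoumarin); 5 methyl 3,3-dichloroacrylate
Product: 6 methyl 3-chloro-3-[(7-methoxy-2-oxo-2H-chromen-6-yl)oxy]prop-2-enoate (E/Z mixture)
Conditions: K2CO3, 5 (1.5 equiv), DMF, 20 °C
Reagents that add atoms: none
Why: vinylic substitution by addition-elimination of a phenoxide on a β,β-dihaloacrylate is well known, and the first aryloxy group donates into the acrylate and slows a second displacement, so an excess of 5 should hold the reaction at the mono-ether.

Step 4
Reactants: 6 methyl 3-chloro-3-[(7-methoxy-2-oxo-2H-chromen-6-yl)oxy]prop-2-enoate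
Product: 7 methyl 3-[(7-methoxy-2-oxo-2H-chromen-6-yl)oxy]prop-2-ynoate
Conditions: LiN(SiMe3)2 (1.2 equiv), THF, −78 to 0 °C; cold pH 7 buffer, rapid extraction
Reagents that add atoms: none
Why: base-induced dehydrohalogenation of a 1-halovinyl aryl ether is the usual way to aryl ynol ethers and the same elimination turns β-chloroacrylates into propiolates, both isomers of 6 converge once the α-hydrogen is removed and chloride leaves, and the bulky silazide should neither add to the new triple bond nor open the lactone.

Step 5
Reactants: 3 (3Z)-1,4-dimethoxy-1,3-bis(trimethylsilyloxy)buta-1,3-diene; 7 methyl 3-[(7-methoxy-2-oxo-2H-chromen-6-yl)oxy]prop-2-ynoate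
Product: 10 methyl 4,6-dihydroxy-3-methoxy-2-[(7-methoxy-2-oxo-2H-chromen-6-yl)oxy]benzoate, via cyclohexadiene adduct 8 (not isolated), via bis(trimethylsilyl) ether 9 (not isolated)
Conditions: 3 (2.5 equiv), PhMe, sealed tube, 100 °C; then 1 M HCl, THF, 20 °C
Reagents that add atoms: none
Why: Proposed new method: the very electron-rich diene 3 and the push-pull alkyne 7 should combine in a strongly asynchronous normal-demand [4+2] cycloaddition, at its limit a vinylogous Mukaiyama-Michael addition followed by collapse of the allenolate onto the silyloxycarbenium carbon, in which diene terminus C6 bonds to the aryloxy-bearing β-carbon C5 and ketene acetal carbon C8a bonds to the α-carbon C4a. The closest known reaction type is the Diels-Alder addition and aromatisation of 1-methoxy-1,3-bis(silyloxy)butadienes with propiolates and acetylenedicarboxylates to give resorcylates, for which a 3-aryloxypropiolate has not served as the two-carbon partner. The one ring formed, the benzene ring of unit B, is closed in this intermolecular [4+2] mode with two new σ-bonds, after which adduct 8 aromatises by 1,4-loss of methanol (methoxy of C8a, hydrogen of C6) to 9 and dilute acid hydrolyses the two silyl ethers. The two sp3 carbons of 8 (C6 and C8a) are transient and vanish on aromatisation, so nothing has to control them. The step needs head-to-tail regioselectivity, secured because ester and aryloxy group both make C5 the electrophilic carbon while three of the four donors of 3 push electron density onto C6, and it needs chemoselectivity for the alkyne over the C3=C4 bond of unit A, secured because a 7-alkoxycoumarin is a far poorer dienophile than an ynoate. Heating is tolerable because an aryl ynol ether has no β-hydrogen for retro-ene loss of a ketene, and the ether oxygen shares its lone pair with the coumarin ring, which tempers its deactivating effect on the triple bond.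

Step 6
Reactants: 10 methyl 4,6-dihydroxy-3-methoxy-2-[(7-methoxy-2-oxo-2H-chromen-6-yl)oxy]benzoate
Product: 11 methyl 6-hydroxy-3,4-dimethoxy-2-[(7-methoxy-2-oxo-2H-chromen-6-yl)oxy]benzoate
Conditions: MeI (1.05 equiv), K2CO3, acetone, 20 °C
Reagents that add atoms: iodomethane, CI
Why: this Williamson etherification should select the C7 hydroxyl because the C8a hydroxyl is held in a hydrogen bond to the ester carbonyl and is less acidic, which is the usual outcome when 2,4-dihydroxybenzoates meet one equivalent of alkyl halide and a weak base.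

Step 7
Reactants: 11 methyl 6-hydroxy-3,4-dimethoxy-2-[(7-methoxy-2-oxo-2H-chromen-6-yl)oxy]benzoate
Product: 12 methyl 6-acetoxy-3,4-dimethoxy-2-[(7-methoxy-2-oxo-2H-chromen-6-yl)oxy]benzoate
Conditions: Ac2O, pyridine, DMAP (cat.), CH2Cl2, 20 °C
Reagents that add atoms: acetic anhydride, CC(=O)OC(C)=O
Why: DMAP-catalysed O-acylation overcomes the hydrogen bond and the ortho crowding of the only remaining phenol and leaves every other group untouched.

Step 8
Reactants: 12 methyl 6-acetoxy-3,4-dimethoxy-2-[(7-methoxy-2-oxo-2H-chromen-6-yl)oxy]benzoate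
Product: 13 4-hydroxy-6,7-dimethoxy-5-[(7-methoxy-2-oxo-2H-chromen-6-yl)oxy]-2H-chromen-2-one
Conditions: LiN(SiMe3)2 (3 equiv), THF (dilute), −78 to 20 °C; then 1 M HCl
Reagents that add atoms: none
Why: the intramolecular Claisen (Dieckmann-type) condensation of methyl O-acetylsalicylates is the classical entry to 4-hydroxycoumarins, the acetate enolate attacking the neighbouring ester in a 6-exo-trig closure that forms C3-C4, with deprotonation of the acidic product driving the equilibrium and the hindered amide sparing the lactone of unit A.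

Step 9
Reactants: 13 4-hydroxy-6,7-dimethoxy-5-[(7-methoxy-2-oxo-2H-chromen-6-yl)oxy]-2H-chromen-2-one
Product: 14 6,7-dimethoxy-5-[(7-methoxy-2-oxo-2H-chromen-6-yl)oxy]-2-oxo-2H-chromen-4-yl trifluoromethanesulfonate
Conditions: Tf2O, Et3N, CH2Cl2, −20 to 0 °C
Reagents that add atoms: trifluoromethanesulfonic anhydride, O=S(=O)(OS(=O)(=O)C(F)(F)F)C(F)(F)F
Why: O-sulfonylation of the vinylogous acid (enol triflate formation) is routine for 4-hydroxycoumarins, and no other hydroxyl group is present.

Step 10
Reactants: 14 6,7-dimethoxy-5-[(7-methoxy-2-oxo-2H-chromen-6-yl)oxy]-2-oxo-2H-chromen-4-yl trifluoromethanesulfonate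
Product: 15 6,7-dimethoxy-5-[(7-methoxy-2-oxo-2H-chromen-6-yl)oxy]-2H-chromen-2-one
Conditions: Pd(OAc)2 (5 mol %), PPh3 (10 mol %), HCO2H, Et3N, DMF, 60 °C
Reagents that add atoms: none
Why: in this palladium-catalysed formate hydrogenolysis of an enol triflate, zerovalent palladium inserts into the activated C4-O bond, formate replaces triflate and loses CO2, and reductive elimination gives C4-H without touching the C3=C4 bonds, the lactones or the aryl ethers.

Step 11
Reactants: 15 6,7-dimethoxy-5-[(7-methoxy-2-oxo-2H-chromen-6-yl)oxy]-2H-chromen-2-one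
Product: 16 6,7-dihydroxy-5-[(7-hydroxy-2-oxo-2H-chromen-6-yl)oxy]-2H-chromen-2-one (CNP0197949.0)
Conditions: BBr3 (8 equiv), CH2Cl2, −78 to 20 °C; then H2O, under argon
Reagents that add atoms: none
Why: Lewis-acid ether cleavage with BBr3 removes each methyl group by bromide attack at the methyl carbon, a path closed to the diaryl ether, and it is the usual way from methoxycoumarins to hydroxycoumarins when enough reagent is used to saturate both lactone carbonyls.

Compound list
1 | methyl 4-methoxy-3-oxobutanoate | COCC(=O)CC(=O)OC | starting material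
2 | methyl 4-methoxy-3-(trimethylsilyloxy)but-2-enoate (E/Z mixture) | COCC(O[Si](C)(C)C)=CC(=O)OC | intermediate
3 | (3Z)-1,4-dimethoxy-1,3-bis(trimethylsilyloxy)buta-1,3-diene | CO/C=C(\O[Si](C)(C)C)C=C(OC)O[Si](C)(C)C | intermediate
4 | isoscopoletin (6-hydroxy-7-methoxy-2H-chromen-2-one) | COc1cc2oc(=O)ccc2cc1O | starting material
5 | methyl 3,3-dichloroacrylate | COC(=O)C=C(Cl)Cl | starting material
6 | methyl 3-chloro-3-[(7-methoxy-2-oxo-2H-chromen-6-yl)oxy]prop-2-enoate (E/Z mixture) | COC(=O)C=C(Cl)Oc1cc2ccc(=O)oc2cc1OC | intermediate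
7 | methyl 3-[(7-methoxy-2-oxo-2H-chromen-6-yl)oxy]prop-2-ynoate | COC(=O)C#COc1cc2ccc(=O)oc2cc1OC | intermediate
8 | methyl 3,6-dimethoxy-2-[(7-methoxy-2-oxo-2H-chromen-6-yl)oxy]-4,6-bis(trimethylsilyloxy)cyclohexa-1,4-diene-1-carboxylate (diastereomer mixture, not isolated) | COC(=O)C1=C(Oc2cc3ccc(=O)oc3cc2OC)C(OC)C(O[Si](C)(C)C)=CC1(OC)O[Si](C)(C)C | intermediate
9 | methyl 3-methoxy-2-[(7-methoxy-2-oxo-2H-chromen-6-yl)oxy]-4,6-bis(trimethylsilyloxy)benzoate (not isolated) | COC(=O)c1c(O[Si](C)(C)C)cc(O[Si](C)(C)C)c(OC)c1Oc1cc2ccc(=O)oc2cc1OC | intermediate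
10 | methyl 4,6-dihydroxy-3-methoxy-2-[(7-methoxy-2-oxo-2H-chromen-6-yl)oxy]benzoate | COC(=O)c1c(O)cc(O)c(OC)c1Oc1cc2ccc(=O)oc2cc1OC | intermediate
11 | methyl 6-hydroxy-3,4-dimethoxy-2-[(7-methoxy-2-oxo-2H-chromen-6-yl)oxy]benzoate | COC(=O)c1c(O)cc(OC)c(OC)c1Oc1cc2ccc(=O)oc2cc1OC | intermediate
12 | methyl 6-acetoxy-3,4-dimethoxy-2-[(7-methoxy-2-oxo-2H-chromen-6-yl)oxy]benzoate | COC(=O)c1c(OC(C)=O)cc(OC)c(OC)c1Oc1cc2ccc(=O)oc2cc1OC | intermediate
13 | 4-hydroxy-6,7-dimethoxy-5-[(7-methoxy-2-oxo-2H-chromen-6-yl)oxy]-2H-chromen-2-one | O=c1cc(O)c2c(Oc3cc4ccc(=O)oc4cc3OC)c(OC)c(OC)cc2o1 | intermediate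
14 | 6,7-dimethoxy-5-[(7-methoxy-2-oxo-2H-chromen-6-yl)oxy]-2-oxo-2H-chromen-4-yl trifluoromethanesulfonate | O=c1cc(OS(=O)(=O)C(F)(F)F)c2c(Oc3cc4ccc(=O)oc4cc3OC)c(OC)c(OC)cc2o1 | intermediate
15 | 6,7-dimethoxy-5-[(7-methoxy-2-oxo-2H-chromen-6-yl)oxy]-2H-chromen-2-one | O=c1ccc2c(Oc3cc4ccc(=O)oc4cc3OC)c(OC)c(OC)cc2o1 | intermediate
16 | 6,7-dihydroxy-5-[(7-hydroxy-2-oxo-2H-chromen-6-yl)oxy]-2H-chromen-2-one (CNP0197949.0) | O=c1ccc2cc(Oc3c(O)c(O)cc4oc(=O)ccc34)c(O)cc2o1 | target

Total steps: 11. Longest linear sequence: 9 steps (4 to 16 through steps 3 to 11). The branch from 1 through steps 1, 2 and 5 to 11 is equally long.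

Steps most likely to fail

1. Step 5. The donor on the triple bond may slow the cycloaddition so much that silyl migration and hydrolysis of the diene win. A stepwise pathway may also expel aryloxide from the zwitterion before the ring closes. The fallback gives up the ring construction and makes the C5-O bond on intact coumarins by known chemistry, setting out from 4. Bromination ortho to the free 6-hydroxyl, C7 being blocked (NBS, MeCN, 0 °C), should give 5-bromo-6-hydroxy-7-methoxycoumarin F1. O-methylation (MeI, K2CO3, acetone) should then give 5-bromo-6,7-dimethoxycoumarin F2. An Ullmann diaryl ether coupling of F2 with a second equivalent of 4 (CuI, picolinic acid, K3PO4, DMSO, 90 °C) comes back to the route at 15.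

2. Step 4. The push-pull alkyne may be lost as it forms, through addition of base or adventitious water across the triple bond or through oligomerisation during isolation. The fallback sets out from 6 and uses it directly as the two-carbon partner at the alkene oxidation level, so the elimination is moved behind the ring formation. Heating 6 with 3 in toluene, or applying high pressure, should give methyl 2-chloro-3,6-dimethoxy-2-[(7-methoxy-2-oxo-2H-chromen-6-yl)oxy]-4,6-bis(trimethylsilyloxy)cyclohex-4-ene-1-carboxylate F3. Its hydrogen α to the ester and its β-chloride are removed by Et3N. This comes back to the route at 8, which goes on to 10 as in step 5.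

3. Step 8. The aryl acetate enolate may fragment to ketene and phenoxide, or the acetyl group may be transferred to liberated methoxide, faster than the enolate attacks the doubly ortho-substituted ester. The fallback sets out from 11 and forms C3-C4 by olefination under neutral conditions. (Triphenylphosphoranylidene)ketene, Ph3P=C=C=O, in refluxing toluene should add the phenol to give the ester ylide methyl 3,4-dimethoxy-2-[(7-methoxy-2-oxo-2H-chromen-6-yl)oxy]-6-[(triphenylphosphoranylidene)acetoxy]benzoate F4. An intramolecular Wittig reaction of F4 on the ester carbonyl should give 4,6,7-trimethoxy-5-[(7-methoxy-2-oxo-2H-chromen-6-yl)oxy]-2H-chromen-2-one F5. Selective hydrolysis of its vinylogous ester methoxy group (aqueous HCl, dioxane, 80 °C) comes back to the route at 13.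

Further compounds
F1 | step 5 | 5-bromo-6-hydroxy-7-methoxy-2H-chromen-2-one | COc1cc2oc(=O)ccc2c(Br)c1O
F2 | step 5 | 5-bromo-6,7-dimethoxy-2H-chromen-2-one | COc1cc2oc(=O)ccc2c(Br)c1OC
F3 | step 4 | methyl 2-chloro-3,6-dimethoxy-2-[(7-methoxy-2-oxo-2H-chromen-6-yl)oxy]-4,6-bis(trimethylsilyloxy)cyclohex-4-ene-1-carboxylate (diastereomer mixture) | COC(=O)C1C(Cl)(Oc2cc3ccc(=O)oc3cc2OC)C(OC)C(O[Si](C)(C)C)=CC1(OC)O[Si](C)(C)C
F4 | step 8 | methyl 3,4-dimethoxy-2-[(7-methoxy-2-oxo-2H-chromen-6-yl)oxy]-6-[(triphenylphosphoranylidene)acetoxy]benzoate | COC(=O)c1c(OC(=O)C=P(c2ccccc2)(c2ccccc2)c2ccccc2)cc(OC)c(OC)c1Oc1cc2ccc(=O)oc2cc1OC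
F5 | step 8 | 4,6,7-trimethoxy-5-[(7-methoxy-2-oxo-2H-chromen-6-yl)oxy]-2H-chromen-2-one | O=c1cc(OC)c2c(Oc3cc4ccc(=O)oc4cc3OC)c(OC)c(OC)cc2o1
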